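**Assumption:** (−)-Epigallocatechin (tea catechin, ≥95 %) is taken as a commercial chiral starting material. The target SMILES corresponds to its (2R,3R) 3-O-(E)-feruloyl ester.

## Retrosynthetic overview

1. Rings A, B, C and both stereocentres (2R,3R) are bought intact as (−)-epigallocatechin **1**. No bond to C2 or C3 is broken anywhere, so the route only has to append the feruloyl unit to O3.
2. The five phenols are capped with MOMCl **2** to give **3**; trichloroethylene **4** then converts the free 3-OH into the terminal ynol ether **5** (C3–O bond untouched).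
3. Vanillin **6** is protected as MOM ether **7**, which supplies the guaiacyl ring and Cβ.
4. Key disconnection: the ester C=O and the Cα=Cβ bond of **8** are made together from **5** + **7** by alkyne–carbonyl metathesis, i.e. [2+2] cycloaddition to a 2H-oxete followed by conrotatory 4π-electrocyclic ring opening to the (E)-enoate. Acid then removes the six MOM groups to give **9**.
5. Ring order: A/B/C (in **1**) and the guaiacyl ring (in **6**) are purchased. The only ring formed is the transient oxete in the key step, which opens in the same operation.

## Route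

**Step 1**
Reactants: **1** (−)-epigallocatechin; **2** chloromethyl methyl ether
Product: **3** (2R,3R)-5,7-bis(methoxymethoxy)-2-[3,4,5-tris(methoxymethoxy)phenyl]chroman-3-ol
Conditions: MOMCl (6 equiv), K2CO3 (8 equiv), degassed acetone, Ar, 0 °C → rt
Reagents that add atoms: chloromethyl methyl ether, COCCl
Why: Williamson-type O-alkylation; K2CO3 ionises only the five phenols, so the hindered secondary 3-OH stays free, and no stereocentre is touched.

**Step 2**
Reactants: **3**; **4** trichloroethylene
Product: **5** (2R,3R)-3-(ethynyloxy)-5,7-bis(methoxymethoxy)-2-[3,4,5-tris(methoxymethoxy)phenyl]chromane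
Conditions: KH (2 equiv), THF, 0 °C; Cl2C=CHCl (1.1 equiv), −50 °C → rt; then n-BuLi (3 equiv), −78 → −40 °C; MeOH quench at −78 °C (one pot); Et3N-deactivated SiO2
Reagents that add atoms: trichloroethylene, ClC=C(Cl)Cl (provides the C≡C unit)
Why: Greene ynol-ether synthesis: the alkoxide adds to in situ dichloroacetylene to give the 1,2-dichlorovinyl ether, and n-BuLi effects elimination and Cl/Li exchange to the lithium alkynyl ether, which is protonated; the C3–O bond is never broken, so C3 keeps its configuration.

**Step 3**
Reactants: **6** vanillin; **2** chloromethyl methyl ether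
Product: **7** 3-methoxy-4-(methoxymethoxy)benzaldehyde
Conditions: MOMCl, i-Pr2NEt, CH2Cl2, 0 °C → rt
Reagents that add atoms: chloromethyl methyl ether, COCCl
Why: Phenol O-alkylation; a free phenol would add to the ynol ether and bind the Lewis acid in the next step.

**Step 4 (key step)**
Reactants: **5**; **7**
Product: **8** (2R,3R)-5,7-bis(methoxymethoxy)-2-[3,4,5-tris(methoxymethoxy)phenyl]chroman-3-yl (E)-3-[3-methoxy-4-(methoxymethoxy)phenyl]prop-2-enoate
Conditions: BF3·OEt2 (1.0 equiv), CH2Cl2, 4 Å MS, −78 → −30 °C; Et3N quench
Reagents that add atoms: none (both partners are the listed reactants)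
Why: Alkyne–carbonyl metathesis: the nucleophilic ynol ether and the BF3-activated aldehyde undergo [2+2] cycloaddition to a 2-alkoxy-2H-oxete, whose conrotatory 4π-electrocyclic ring opening turns the aryl group outward and gives the (E)-enoate; the aldehyde oxygen becomes the ester C=O and no sp3 stereocentre is involved.

**Step 5**
Reactants: **8**
Product: **9** epigallocatechin-3-O-ferulate (target)
Conditions: HCl (1.25 M in i-PrOH)/THF, Ar, rt → 35 °C
Reagents that add atoms: none
Why: Acid-catalysed acetal cleavage of the six aryl MOM ethers; the hindered secondary cinnamate survives in a non-nucleophilic alcohol, and C2 does not epimerise under mild acid without heating.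

## Compound list

1 | (−)-epigallocatechin, (2R,3R)-2-(3,4,5-trihydroxyphenyl)chromane-3,5,7-triol | O[C@@H]1Cc2c(O)cc(O)cc2O[C@@H]1c1cc(O)c(O)c(O)c1 | starting material (source of both stereocentres)
2 | chloromethyl methyl ether (MOMCl) | COCCl | starting material
3 | (2R,3R)-5,7-bis(methoxymethoxy)-2-[3,4,5-tris(methoxymethoxy)phenyl]chroman-3-ol | O[C@@H]1Cc2c(OCOC)cc(OCOC)cc2O[C@@H]1c1cc(OCOC)c(OCOC)c(OCOC)c1 | intermediate
4 | trichloroethylene | ClC=C(Cl)Cl | starting material
5 | (2R,3R)-3-(ethynyloxy)-5,7-bis(methoxymethoxy)-2-[3,4,5-tris(methoxymethoxy)phenyl]chromane | C#CO[C@@H]1Cc2c(OCOC)cc(OCOC)cc2O[C@@H]1c1cc(OCOC)c(OCOC)c(OCOC)c1 | intermediate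
6 | vanillin | COc1cc(C=O)ccc1O | starting material
7 | 3-methoxy-4-(methoxymethoxy)benzaldehyde | COCOc1ccc(C=O)cc1OC | intermediate
8 | (2R,3R)-5,7-bis(methoxymethoxy)-2-[3,4,5-tris(methoxymethoxy)phenyl]chroman-3-yl (E)-3-[3-methoxy-4-(methoxymethoxy)phenyl]prop-2-enoate | COCOc1ccc(/C=C/C(=O)O[C@@H]2Cc3c(OCOC)cc(OCOC)cc3O[C@@H]2c2cc(OCOC)c(OCOC)c(OCOC)c2)cc1OC | intermediate
9 | epigallocatechin-3-O-ferulate, (2R,3R)-5,7-dihydroxy-2-(3,4,5-trihydroxyphenyl)chroman-3-yl (E)-3-(4-hydroxy-3-methoxyphenyl)prop-2-enoate | COc1cc(/C=C/C(=O)O[C@@H]2Cc3c(O)cc(O)cc3O[C@@H]2c2cc(O)c(O)c(O)c2)ccc1O | target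

## Step count and risks

Total steps: 5. Longest linear sequence: 4 (1 → 3 → 5 → 8 → 9).

Steps most likely to fail:

- **Step 2 (ynol ether on the hindered axial 3-OH).** The product is acid- and heat-sensitive, and n-BuLi may also lithiate the MOM-flanked A-ring positions; that is harmless after the MeOH quench but is why 3 equiv are used. Fallback: drop the ynol ether. Acylate **3** with bromoacetyl bromide, convert to the ester-stabilised phosphorane with PPh3, and build the same Cα=Cβ bond with **7** by Wittig olefination.
- **Step 4 ([2+2]/ring opening).** BF3 may hydrate or oligomerise the ynol ether (giving the 3-O-acetate) or erode E-selectivity. Fallback: two-stage Meyer–Schuster route. Trap the lithium alkynyl ether from Step 2 with **7** to give the γ-hydroxy ynol ether, then rearrange it with catalytic Sc(OTf)3 to the same (E)-enoate. The final resort is direct EDC/DMAP esterification of **3** with 4-O-MOM-ferulic acid.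
- **Step 5 (sixfold MOM removal).** Incomplete cleavage, ester solvolysis, or acid-induced opening or epimerisation at the electron-rich benzylic C2 are the risks. Fallback: change the protecting-group plan to fluoride-labile TBS ethers, removed with HF·pyridine. Because silyl ethers do not tolerate KH/n-BuLi, the feruloyl unit would then be installed by the base-free bromoacetate/Wittig sequence or by direct acylation.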